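**Retrosynthetic overview**

1. Remangiflavanone A (24) comes from the tris-MOM flavanone 23 by acetal cleavage. Ring C is closed last, through O1–C2, by enantioselective oxa-Michael addition in chalcone 22, itself the aldol product of acetophenone 21 (ring A) and aldehyde 20 (ring B).
2. The acetyl group at C4a is placed by carbamate-directed lithiation of 16. The isopropenyl group on C2'' is made from the C–B bond of boronate 12 by Zweifel olefination with retention.
3. Key disconnection: C8–C1'' and C2''–C3'' are formed together across a vinyl group, from aryl bromide 5 and the ate complex of boronate 8 with vinyllithium 10 under chiral palladium catalysis, which sets C2''.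
4. Feature used: C8 of ring A carries a CH2 (C1'') bonded to the stereogenic CH (C2''), which bears the C3''–C6'' chain and the isopropenyl group. C1''–C2'' is therefore a two-carbon unit with an aryl group on one carbon and two carbon groups on the other, one of which can stand in as boron.
5. Ring A is phloroglucinol throughout; its single carbamate oxygen (the future O1) directs both the bromination at C8 and the acylation at C4a.

Key step: step 6

Assumption: the antipode of MandyPhos (step 6) and the cinchona pseudo-enantiomer (step 11) are those that give the drawn configurations; the sense of induction at C2'' would be checked by oxidising a sample of 12 to the secondary alcohol.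

**Step 1**
Reactants: 1 phloroglucinol
Product: 2 3,5-dihydroxyphenyl diethylcarbamate
Conditions: 1 (3 equiv), Et2NCOCl (1 equiv), K2CO3, acetone, reflux
Reagents that add atoms: diethylcarbamoyl chloride, CCN(CC)C(Cl)=O
Why: O-carbamoylation of a phenoxide (nucleophilic acyl substitution), held at the mono-carbamate stage by the threefold excess of the cheap symmetric triol, which is washed out with water afterwards.

**Step 2**
Reactants: 2 3,5-dihydroxyphenyl diethylcarbamate
Product: 3 3,5-bis(methoxymethoxy)phenyl diethylcarbamate
Conditions: MOMCl (3 equiv), i-Pr2NEt, CH2Cl2, 0 °C to rt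
Reagents that add atoms: chloromethyl methyl ether, COCCl
Why: O-alkylation of both remaining phenols with an α-chloro ether (MOM protection); the carbamate is inert to amine base.

**Step 3**
Reactants: 3 3,5-bis(methoxymethoxy)phenyl diethylcarbamate
Product: 5 2-bromo-3,5-bis(methoxymethoxy)phenyl diethylcarbamate, via aryllithium 4 (not isolated)
Conditions: s-BuLi, TMEDA, THF, −78 °C; BrCCl2CCl2Br, −78 °C to rt
Reagents that add atoms: 1,2-dibromo-1,1,2,2-tetrachloroethane, BrC(Cl)(Cl)C(Cl)(Cl)Br
Why: Directed ortho-metalation in which the carbamate, the strongest director on the ring, and the neighbouring MOM ether together place lithium at C2 (C6 is the same by symmetry) and not between the two MOM ethers, followed by bromine transfer; −78 °C should suppress the anionic ortho-Fries shift.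

**Step 4**
Reactants: 6 4-bromo-2-methylbut-1-ene
Product: 8 (3-methylbut-3-enyl)boronic acid pinacol ester, via Grignard reagent 7 (not isolated)
Conditions: Mg, THF, 25–40 °C; i-PrOBpin, −78 °C to rt; aq. NH4Cl
Reagents that add atoms: 2-isopropoxy-4,4,5,5-tetramethyl-1,3,2-dioxaborolane, CC(C)OB1OC(C)(C)C(C)(C)O1
Why: Grignard formation and borylation with an alkoxy pinacol borate; the homoallylic Grignard reagent is stable and the alkene takes no part.

**Step 5**
Reactants: 9 tetravinyltin
Product: 10 vinyllithium
Conditions: n-BuLi (hexanes), pentane, rt; solid washed with pentane under argon, dissolved in THF and titrated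
Reagents that add atoms: n-butyllithium, [Li]CCCC
Why: Tin–lithium exchange driven by precipitation of vinyllithium from the hydrocarbon, which should give the halide-free reagent that the palladium step needs.

**Step 6**
Reactants: 8 (3-methylbut-3-enyl)boronic acid pinacol ester; 10 vinyllithium; 5 2-bromo-3,5-bis(methoxymethoxy)phenyl diethylcarbamate
Product: 12 2-[(2R)-5-methyl-2-(4,4,5,5-tetramethyl-1,3,2-dioxaborolan-2-yl)hex-5-en-1-yl]-3,5-bis(methoxymethoxy)phenyl diethylcarbamate, via vinyl boronate ate complex 11 (not isolated)
Conditions: 8, 10 (1.0 equiv), THF, 0 °C to rt; then 5, Pd(OAc)2 (3 mol%), MandyPhos (3.6 mol%, bis(4-methoxy-3,5-dimethylphenyl)phosphino type, antipode giving 2''R), KOSO2CF3 (2 equiv), THF, 60 °C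
Reagents that add atoms: none
Why: Zerovalent palladium formed from Pd(OAc)2 and the bisphosphine inserts into the C8–Br bond of 5, KOSO2CF3 takes bromide off the metal as insoluble KBr, and the resulting cationic aryl–palladium species (divalent palladium) binds the boron-bound vinyl group of 11. This binding triggers a 1,2-metallate shift in which the 3-methylbut-3-enyl group moves from boron to the α-carbon (C2'') anti to palladium while palladium bonds to the terminal carbon (C1''); reductive elimination then joins C1'' to C8, so C2''–C3'' and C8–C1'' form in one operation. The closest known reaction type is the palladium-catalysed enantioselective conjunctive cross-coupling of vinylboron ate complexes with aryl triflates, or with aryl halides in the presence of a triflate salt; no ring is closed. The new stereocentre C2'' is controlled by the chiral ferrocenyl bisphosphine on palladium, which selects the enantioface of the vinyl group, and it should appear as a configurationally stable 2''R C–B centre. The step needs the boron-bound vinyl group to react in preference to the remote 1,1-disubstituted alkene and the carbamate: only that vinyl group is activated by tetracoordinate boron, Heck insertion into a 1,1-disubstituted alkene is slow, all vinyllithium is bound in 11 before 5 is added, and palladium does not insert into a carbamate C–O bond. The two ortho oxygen substituents of 5 make oxidative addition and alkene binding slower than in reported cases, which is the main uncertainty of the route.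

**Step 7**
Reactants: 12 secondary pinacol boronate; 13 2-bromopropene
Product: 16 2-[(2R)-5-methyl-2-(prop-1-en-2-yl)hex-5-en-1-yl]-3,5-bis(methoxymethoxy)phenyl diethylcarbamate, via isopropenyllithium 14 (not isolated), via isopropenyl boronate complex 15 (not isolated)
Conditions: 13, t-BuLi (2 equiv), Et2O, −78 °C; 12, THF, −78 °C; I2 (small excess), THF, −78 °C; NaOCH3, MeOH, −78 to 0 °C; aq. Na2S2O3
Reagents that add atoms: none
Why: Zweifel olefination, in which isopropenyllithium adds to boron, iodine activates the boron-bound alkene so that the secondary alkyl group migrates from boron to carbon with retention at C2'', and methoxide-induced anti elimination of boron and iodide gives the isopropenyl group; the 2''R centre is carried over unchanged, the carbamate is less electrophilic than boron at −78 °C, and a small excess of iodine with a cold thiosulfate quench should spare the electron-rich ring and the remote alkene.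

**Step 8**
Reactants: 16 diene carbamate
Product: 18 2-acetyl-6-[(2R)-5-methyl-2-(prop-1-en-2-yl)hex-5-en-1-yl]-3,5-bis(methoxymethoxy)phenyl diethylcarbamate, via aryllithium 17 (not isolated)
Conditions: s-BuLi, TMEDA, THF, −78 °C; CH3C(O)N(OCH3)CH3, −78 °C; aq. NH4Cl
Reagents that add atoms: N-methoxy-N-methylacetamide, CC(=O)N(C)OC
Why: Directed ortho-metalation followed by Weinreb ketone synthesis, in which the carbamate, a stronger director than a MOM ether, steers lithium to the one free position beside it (C4a, also flanked by the C5 MOM ether) and not to C6 or the benzylic C1''; the chelated tetrahedral adduct releases the methyl ketone only on work-up.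

**Step 9**
Reactants: 19 4-hydroxybenzaldehyde
Product: 20 4-(methoxymethoxy)benzaldehyde
Conditions: MOMCl, i-Pr2NEt, CH2Cl2, 0 °C to rt
Reagents that add atoms: chloromethyl methyl ether, COCCl
Why: MOM protection of the phenol by O-alkylation, so that the aldehyde can be used in a hydroxide-mediated aldol condensation without phenoxide deactivation.

**Step 10**
Reactants: 18 acetyl carbamate; 20 4-(methoxymethoxy)benzaldehyde
Product: 22 (2E)-1-{2-hydroxy-4,6-bis(methoxymethoxy)-3-[(2R)-5-methyl-2-(prop-1-en-2-yl)hex-5-en-1-yl]phenyl}-3-[4-(methoxymethoxy)phenyl]prop-2-en-1-one, via hydroxyacetophenone 21 (not isolated)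
Conditions: KOH (excess), EtOH/H2O, 80 °C; cool to 20 °C, 20 (1.5 equiv); AcOH to pH 6 at 0 °C
Reagents that add atoms: none
Why: Saponification of the aryl carbamate followed in the same medium by Claisen–Schmidt aldol condensation; in the protic medium hydroxide attack on the carbamate should outrun carbamoyl transfer to the ketone enolate, and the freed 2-hydroxyacetophenone condenses with the non-enolisable aldehyde to the E-chalcone, which is stable in base as its phenolate, while MOM ethers, alkenes and C2'' are inert to hydroxide.

**Step 11**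
Reactants: 22 chalcone
Product: 23 (2S)-5,7-bis(methoxymethoxy)-2-[4-(methoxymethoxy)phenyl]-8-[(2R)-5-methyl-2-(prop-1-en-2-yl)hex-5-en-1-yl]-2,3-dihydro-4H-chromen-4-one
Conditions: quinidine- or quinine-derived 3,5-bis(trifluoromethyl)phenyl thiourea (20 mol%; whichever pseudo-enantiomer gives 2S), toluene, 25 °C
Reagents that add atoms: none
Why: Enantioselective intramolecular oxa-Michael addition (6-endo-trig) under bifunctional catalysis, in which the tertiary amine of the catalyst activates the 2'-phenol and the thiourea binds the enone carbonyl, so that O1 adds to one face of C2 and the catalyst sets the 2S centre; the remote C2'' centre is untouched and should not bias the face selection.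

**Step 12**
Reactants: 23 tris-MOM flavanone
Product: 24 remangiflavanone A, (2S)-5,7-dihydroxy-2-(4-hydroxyphenyl)-8-[(2R)-5-methyl-2-(prop-1-en-2-yl)hex-5-en-1-yl]-2,3-dihydro-4H-chromen-4-one
Conditions: HCl (1.5 M), MeOH/H2O, 35 °C, stopped at full conversion
Reagents that add atoms: none
Why: Acid-catalysed solvolysis of the three aryl MOM acetals (transacetalisation to dimethoxymethane); dilute acid at modest temperature should spare the two 1,1-disubstituted alkenes, and without base there is no retro-oxa-Michael opening, so C2 and C2'' are kept.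

**Compound list**

1 | phloroglucinol | Oc1cc(O)cc(O)c1 | starting material
2 | 3,5-dihydroxyphenyl diethylcarbamate | CCN(CC)C(=O)Oc1cc(O)cc(O)c1 | intermediate
3 | 3,5-bis(methoxymethoxy)phenyl diethylcarbamate | CCN(CC)C(=O)Oc1cc(OCOC)cc(OCOC)c1 | intermediate
4 | 2-lithio-3,5-bis(methoxymethoxy)phenyl diethylcarbamate (not isolated) | CCN(CC)C(=O)Oc1cc(OCOC)cc(OCOC)c1[Li] | intermediate
5 | 2-bromo-3,5-bis(methoxymethoxy)phenyl diethylcarbamate | CCN(CC)C(=O)Oc1cc(OCOC)cc(OCOC)c1Br | intermediate
6 | 4-bromo-2-methylbut-1-ene | C=C(C)CCBr | starting material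
7 | (3-methylbut-3-enyl)magnesium bromide (not isolated) | C=C(C)CC[Mg]Br | intermediate
8 | (3-methylbut-3-enyl)boronic acid pinacol ester | C=C(C)CCB1OC(C)(C)C(C)(C)O1 | intermediate
9 | tetravinyltin | C=C[Sn](C=C)(C=C)C=C | starting material
10 | vinyllithium | [Li]C=C | intermediate
11 | lithium (3-methylbut-3-enyl)(vinyl) pinacol boronate ate complex (not isolated) | [Li+].C=C(C)CC[B-]1(C=C)OC(C)(C)C(C)(C)O1 | intermediate
12 | 2-[(2R)-5-methyl-2-(4,4,5,5-tetramethyl-1,3,2-dioxaborolan-2-yl)hex-5-en-1-yl]-3,5-bis(methoxymethoxy)phenyl diethylcarbamate | C=C(C)CC[C@H](Cc1c(OCOC)cc(OCOC)cc1OC(=O)N(CC)CC)B1OC(C)(C)C(C)(C)O1 | intermediate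
13 | 2-bromopropene | C=C(C)Br | starting material
14 | isopropenyllithium (not isolated) | [Li]C(C)=C | intermediate
15 | lithium isopropenyl boronate ate complex of 12 (not isolated) | [Li+].C=C(C)CC[C@H](Cc1c(OCOC)cc(OCOC)cc1OC(=O)N(CC)CC)[B-]1(C(C)=C)OC(C)(C)C(C)(C)O1 | intermediate
16 | 2-[(2R)-5-methyl-2-(prop-1-en-2-yl)hex-5-en-1-yl]-3,5-bis(methoxymethoxy)phenyl diethylcarbamate | C=C(C)CC[C@H](Cc1c(OCOC)cc(OCOC)cc1OC(=O)N(CC)CC)C(=C)C | intermediate
17 | 6-lithio derivative of 16 (lithium at the future C4a, not isolated) | C=C(C)CC[C@H](Cc1c(OCOC)cc(OCOC)c([Li])c1OC(=O)N(CC)CC)C(=C)C | intermediate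
18 | 2-acetyl-6-[(2R)-5-methyl-2-(prop-1-en-2-yl)hex-5-en-1-yl]-3,5-bis(methoxymethoxy)phenyl diethylcarbamate | C=C(C)CC[C@H](Cc1c(OCOC)cc(OCOC)c(C(C)=O)c1OC(=O)N(CC)CC)C(=C)C | intermediate
19 | 4-hydroxybenzaldehyde | O=Cc1ccc(O)cc1 | starting material
20 | 4-(methoxymethoxy)benzaldehyde | COCOc1ccc(C=O)cc1 | intermediate
21 | 1-{2-hydroxy-4,6-bis(methoxymethoxy)-3-[(2R)-5-methyl-2-(prop-1-en-2-yl)hex-5-en-1-yl]phenyl}ethan-1-one (not isolated) | C=C(C)CC[C@H](Cc1c(OCOC)cc(OCOC)c(C(C)=O)c1O)C(=C)C | intermediate
22 | (2E)-1-{2-hydroxy-4,6-bis(methoxymethoxy)-3-[(2R)-5-methyl-2-(prop-1-en-2-yl)hex-5-en-1-yl]phenyl}-3-[4-(methoxymethoxy)phenyl]prop-2-en-1-one | C=C(C)CC[C@H](Cc1c(OCOC)cc(OCOC)c(C(=O)/C=C/c2ccc(OCOC)cc2)c1O)C(=C)C | intermediate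
23 | (2S)-5,7-bis(methoxymethoxy)-2-[4-(methoxymethoxy)phenyl]-8-[(2R)-5-methyl-2-(prop-1-en-2-yl)hex-5-en-1-yl]-2,3-dihydro-4H-chromen-4-one | C=C(C)CC[C@H](Cc1c(OCOC)cc(OCOC)c2c1O[C@H](c1ccc(OCOC)cc1)CC2=O)C(=C)C | intermediate
24 | remangiflavanone A | C=C(C)CC[C@H](Cc1c(O)cc(O)c2c1O[C@H](c1ccc(O)cc1)CC2=O)C(=C)C | target

**Step count and risks**

Total step count: 12. Longest linear sequence: 9 steps (1, 2, 3, 6, 7, 8, 10, 11, 12, from phloroglucinol).

The three steps most likely to fail:

Step 6. Oxidative addition into the electron-rich bromide flanked by two oxygen substituents may be slow, bromide may inhibit the catalyst despite the triflate salt, and enantioface selection may be poor on this hindered aryl group. The fallback makes the same C–B stereocentre by lithiation–borylation and sets out from 3. Aryllithium 4, generated as in step 3, is treated with 2-(iodomethyl)-4,4,5,5-tetramethyl-1,3,2-dioxaborolane to give, after 1,2-shift with loss of iodide, 2-[(4,4,5,5-tetramethyl-1,3,2-dioxaborolan-2-yl)methyl]-3,5-bis(methoxymethoxy)phenyl diethylcarbamate F1. Commercial 4-methylpent-4-en-1-ol is converted with diisopropylcarbamoyl chloride into 4-methylpent-4-en-1-yl diisopropylcarbamate F2. Deprotonation with s-BuLi/(−)-sparteine in Et2O at −78 °C removes the pro-S hydrogen and gives (S)-1-lithio-4-methylpent-4-en-1-yl diisopropylcarbamate F3. F3 adds to the boron of F1 with retention to give the boronate complex F4. On warming (with MgBr2·OEt2 if needed) the benzylic group migrates from boron to carbon with inversion and expels the carbamate, which should give 12 with the 2''R configuration. The route is rejoined at 12.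

Step 10. Carbamoyl transfer from oxygen to the enolate carbon of the neighbouring acetyl group (a Baker–Venkataraman-type shift) may compete with hydrolysis, and hydrolysis of the doubly flanked carbamate may be slow. The fallback removes the carbamate before the ketone is present and sets out from 16. Lithiation as in step 8 (aryllithium 17) and quenching with BrCCl2CCl2Br should give 2-bromo-6-[(2R)-5-methyl-2-(prop-1-en-2-yl)hex-5-en-1-yl]-3,5-bis(methoxymethoxy)phenyl diethylcarbamate F5. Reductive cleavage of the carbamate with LiAlH4 in THF at 0 °C gives 2-bromo-6-[(2R)-5-methyl-2-(prop-1-en-2-yl)hex-5-en-1-yl]-3,5-bis(methoxymethoxy)phenol F6. Treatment with n-BuLi (2.2 equiv) in THF at −78 °C deprotonates the phenol and exchanges bromine for lithium to give the C,O-dilithio species F7. Acylation with N-methoxy-N-methylacetamide and aqueous work-up gives 21. The route is rejoined at 21, which is condensed with 20 under the aldol conditions of step 10.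

Step 11. Face selection at C2 may be poor, and reversible ring opening under the amine catalyst may erode it, giving a mixture of C2 epimers. The fallback separates the epimers by catalyst-controlled reduction and sets out from 22. Cyclisation with sodium acetate in refluxing EtOH gives 23 together with its C2 epimer, (2R)-5,7-bis(methoxymethoxy)-2-[4-(methoxymethoxy)phenyl]-8-[(2R)-5-methyl-2-(prop-1-en-2-yl)hex-5-en-1-yl]-2,3-dihydro-4H-chromen-4-one F8. Asymmetric transfer hydrogenation of the mixture with RuCl(p-cymene)(TsDPEN) (the antipode matched to the 2R epimer) and HCO2H/Et3N, used as a kinetic resolution, should reduce F8 to the cis-(2R,4R)-flavan-4-ol F9 and leave 23 unreduced; the isolated alkenes are not touched. 23 is separated from F9 by chromatography, and the route is rejoined at 23.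

**Further compounds**

F1 | step 6 | 2-[(4,4,5,5-tetramethyl-1,3,2-dioxaborolan-2-yl)methyl]-3,5-bis(methoxymethoxy)phenyl diethylcarbamate | CCN(CC)C(=O)Oc1cc(OCOC)cc(OCOC)c1CB1OC(C)(C)C(C)(C)O1
F2 | step 6 | 4-methylpent-4-en-1-yl diisopropylcarbamate | C=C(C)CCCOC(=O)N(C(C)C)C(C)C
F3 | step 6 | (S)-1-lithio-4-methylpent-4-en-1-yl diisopropylcarbamate | C=C(C)CC[C@H]([Li])OC(=O)N(C(C)C)C(C)C
F4 | step 6 | lithium boronate complex of F1 and F3 | [Li+].C=C(C)CC[C@H]([B-]1(Cc2c(OCOC)cc(OCOC)cc2OC(=O)N(CC)CC)OC(C)(C)C(C)(C)O1)OC(=O)N(C(C)C)C(C)C
F5 | step 10 | 2-bromo-6-[(2R)-5-methyl-2-(prop-1-en-2-yl)hex-5-en-1-yl]-3,5-bis(methoxymethoxy)phenyl diethylcarbamate | C=C(C)CC[C@H](Cc1c(OCOC)cc(OCOC)c(Br)c1OC(=O)N(CC)CC)C(=C)C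
F6 | step 10 | 2-bromo-6-[(2R)-5-methyl-2-(prop-1-en-2-yl)hex-5-en-1-yl]-3,5-bis(methoxymethoxy)phenol | C=C(C)CC[C@H](Cc1c(OCOC)cc(OCOC)c(Br)c1O)C(=C)C
F7 | step 10 | C,O-dilithio derivative of F6 | C=C(C)CC[C@H](Cc1c(OCOC)cc(OCOC)c([Li])c1O[Li])C(=C)C
F8 | step 11 | (2R)-5,7-bis(methoxymethoxy)-2-[4-(methoxymethoxy)phenyl]-8-[(2R)-5-methyl-2-(prop-1-en-2-yl)hex-5-en-1-yl]-2,3-dihydro-4H-chromen-4-one | C=C(C)CC[C@H](Cc1c(OCOC)cc(OCOC)c2c1O[C@@H](c1ccc(OCOC)cc1)CC2=O)C(=C)C
F9 | step 11 | (2R,4R)-5,7-bis(methoxymethoxy)-2-[4-(methoxymethoxy)phenyl]-8-[(2R)-5-methyl-2-(prop-1-en-2-yl)hex-5-en-1-yl]-3,4-dihydro-2H-chromen-4-ol | C=C(C)CC[C@H](Cc1c(OCOC)cc(OCOC)c2c1O[C@@H](c1ccc(OCOC)cc1)C[C@H]2O)C(=C)C
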